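**Plan**

1. Numbering: C1 acyl bridgehead, C2 ketone, C3 CH, C4 enol carbon, C5 prenyl bridgehead, C6 CH2, C7 prenyl CH, C8 methyl/homoprenyl carbon, C9 bridging ketone, C10 side-chain carbonyl; ring A = C1–C2–C3–C4–C5–C9, ring B = C1–C8–C7–C6–C5–C9.
2. Retrosynthetic cuts, in order: C1–C10 (bridgehead acylation); C4–C5 of ring A (key step); C1–C2 and C8–homoprenyl (conjugate addition–aldol); C5–prenyl; C8–CH3; C1–C8 and C6–C7 of ring B (Michael–aldol annulation).
3. Forward: ring B is made first from 5-methylhex-4-enal and methyl vinyl ketone and then substituted at C8, C5 and C1; ring A is closed second by gold-catalysed 6-endo-dig attack of the C9=C5 enol silane on a bromoalkyne; C2/C4 are then adjusted and C1 is acylated.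
4. Enabling feature: C3 is an unsubstituted methine between the oxygenated C2 and C4, so C2–C3–C4 can be carried as a 3-bromo-1-silyloxypropynyl arm on C1 whose terminal carbon C4 is within reach of C5 of ring B.
5. Stereochemistry: C7 from the (R)-configured prolinol ether catalyst; C8 by copper-mediated addition anti to the C7 prenyl; C1 in the aldol trapping; C5 through the C1 tether in the key step; the side-chain centre from (R)-2-methylbutanoic acid.

Key step: step 10

Remark on the chemistry: the C4-enol/C2-ketone form of the target is taken as one tautomer of the ring-A β-diketone, which is what the final demethylation releases. Centres that are erased later (the carbinol carbon C2, and C5 before step 9) are carried as epimer mixtures; their SMILES leave them undefined.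

**Route**

Step 1
Reactants: 1 5-methylhex-4-enal; 2 but-3-en-2-one (methyl vinyl ketone)
Product: 3 (2R)-2-(3-methylbut-2-en-1-yl)-5-oxohexanal
Conditions: (R)-2-(methoxydiphenylmethyl)pyrrolidine (5 mol%), ethyl 3,4-dihydroxybenzoate (20 mol%), neat, 4 °C
Reagents that add atoms: none
Why: Enamine-mediated organocatalytic Michael addition of an aldehyde to an enone, in which methyl vinyl ketone should attack the E-enamine on the face remote from the methoxydiphenylmethyl group and so set the future C7 centre as R.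

Step 2
Reactants: 3 (2R)-2-(3-methylbut-2-en-1-yl)-5-oxohexanal
Product: 4 (4R)-4-(3-methylbut-2-en-1-yl)cyclohex-2-en-1-one
Conditions: LiOH (0.1 equiv), i-PrOH, rt
Reagents that add atoms: none
Why: Intramolecular aldol condensation (the ring-closing half of a Robinson annulation) forms ring B, and the mild hydroxide conditions should carry the aldehyde α-centre intact into the less labile γ-position of the enone.

Step 3
Reactants: 4 (4R)-4-(3-methylbut-2-en-1-yl)cyclohex-2-en-1-one
Product: 5 trimethyl{[(3R,4R)-3-methyl-4-(3-methylbut-2-en-1-yl)cyclohex-1-en-1-yl]oxy}silane (methyl trans to prenyl)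
Conditions: MeMgBr, CuI·2LiCl (10 mol%), TMSCl, THF, −40 °C
Reagents that add atoms: methylmagnesium bromide, C[Mg]Br; chlorotrimethylsilane, C[Si](C)(C)Cl
Why: Copper-catalysed conjugate addition with in situ silyl trapping gives the enol silane regiospecifically; methyl enters trans to the prenyl group, but that centre is removed again in step 4.

Step 4
Reactants: 5 trimethyl{[(3R,4R)-3-methyl-4-(3-methylbut-2-en-1-yl)cyclohex-1-en-1-yl]oxy}silane
Product: 6 (4R)-3-methyl-4-(3-methylbut-2-en-1-yl)cyclohex-2-en-1-one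
Conditions: Pd(OAc)2 (10 mol%), O2 (1 atm), DMSO, rt
Reagents that add atoms: none
Why: Saegusa–Ito oxidation, in which divalent palladium adds to the enol silane and eliminates the only β-hydrogen, should return the enone with the methyl group on the β-carbon (future C8) and leave the prenyl-bearing centre untouched.

Step 5
Reactants: 6 (4R)-3-methyl-4-(3-methylbut-2-en-1-yl)cyclohex-2-en-1-one
Product: 8 3-methyl-4,6-bis(3-methylbut-2-en-1-yl)cyclohex-2-en-1-one (ring C4 as in 6; both C6 epimers), via lithium dienolate 7 (not isolated)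
Conditions: LDA, THF, −78 °C; then prenyl bromide, −78 to −20 °C
Reagents that add atoms: 1-bromo-3-methylbut-2-ene (prenyl bromide), CC(C)=CCBr
Why: Kinetic α′-deprotonation and SN2 alkylation of the cross-conjugated dienolate (enolate alkylation) installs the future C5 prenyl group, expected mainly trans to the C7 prenyl; the new centre needs no control because it becomes sp2 in step 9.

Step 6
Reactants: 8 3-methyl-4,6-bis(3-methylbut-2-en-1-yl)cyclohex-2-en-1-one; 9 5-bromo-2-methylpent-2-ene; 10 3-(trimethylsilyl)prop-2-ynal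
Product: 13 2-[1-hydroxy-3-(trimethylsilyl)prop-2-yn-1-yl]-3-methyl-3-(4-methylpent-3-en-1-yl)-4,6-bis(3-methylbut-2-en-1-yl)cyclohexan-1-one (arm at ring C2 and methyl at ring C3 cis to the ring-C4 prenyl; homoprenyl trans; carbinol and ring-C6 epimers), via (4-methylpent-3-en-1-yl)magnesium bromide 11 (not isolated), via bromomagnesium enolate 12 (not isolated)
Conditions: 9, Mg, THF, rt; then 8, CuBr·SMe2 (10 mol%), THF, −40 °C; then 10, −78 °C; aq. NH4Cl
Reagents that add atoms: none
Why: Copper-catalysed conjugate addition of the homoprenyl Grignard reagent anti to the pseudoaxial C7 prenyl sets C8 (homoprenyl trans, methyl cis to the C7 prenyl), and the magnesium enolate is then trapped by the ynal in an aldol addition that should occur on the face opposite the homoprenyl group just delivered (the usual trans course of conjugate addition–enolate trapping), placing the arm on C1 cis to the C7 prenyl; the carbinol centre is uncontrolled and is erased in step 12.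

Step 7
Reactants: 13 aldol adduct (name as in step 6)
Product: 14 2-[1-(tert-butyldimethylsilyloxy)-3-(trimethylsilyl)prop-2-yn-1-yl]-3-methyl-3-(4-methylpent-3-en-1-yl)-4,6-bis(3-methylbut-2-en-1-yl)cyclohexan-1-one (ring stereochemistry as in 13)
Conditions: TBSOTf, 2,6-lutidine, CH2Cl2, −78 °C
Reagents that add atoms: tert-butyldimethylsilyl trifluoromethanesulfonate, CC(C)(C)[Si](C)(C)OS(=O)(=O)C(F)(F)F
Why: Silyl ether protection of the secondary propargylic alcohol blocks retro-aldol cleavage and carries the C2 oxygen forward, while one equivalent at −78 °C should not enolise the hindered ketone.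

Step 8
Reactants: 14 silyl ether (name as in step 7)
Product: 15 2-[3-bromo-1-(tert-butyldimethylsilyloxy)prop-2-yn-1-yl]-3-methyl-3-(4-methylpent-3-en-1-yl)-4,6-bis(3-methylbut-2-en-1-yl)cyclohexan-1-one (ring stereochemistry as in 13)
Conditions: NBS, AgNO3 (10 mol%), acetone, 0 °C, dark
Reagents that add atoms: N-bromosuccinimide, O=C1CCC(=O)N1Br
Why: Silver-catalysed desilylative bromination of the alkynylsilane through a silver acetylide is fast at 0 °C, so one equivalent of N-bromosuccinimide should be consumed at the alkyne before the trisubstituted alkenes can react.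

Step 9
Reactants: 15 bromoalkyne ketone (name as in step 8)
Product: 16 6-[3-bromo-1-(tert-butyldimethylsilyloxy)prop-2-yn-1-yl]-1-(tert-butyldimethylsilyloxy)-5-methyl-5-(4-methylpent-3-en-1-yl)-2,4-bis(3-methylbut-2-en-1-yl)cyclohex-1-ene (arm at ring C6 and methyl at ring C5 cis to the ring-C4 prenyl; carbinol epimers)
Conditions: TBSOTf, Et3N, CH2Cl2, 0 °C to rt
Reagents that add atoms: tert-butyldimethylsilyl trifluoromethanesulfonate, CC(C)(C)[Si](C)(C)OS(=O)(=O)C(F)(F)F
Why: Soft enolisation and O-silylation (silyl enol ether formation) removes the accessible C5–H and not the C1–H shielded by quaternary C8 and the bulky arm, so the tetrasubstituted C9=C5 enol silane should form with C1 unchanged and both C5 epimers converging.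

Step 10
Reactants: 16 bromoalkyne enol silane (name as in step 9)
Product: 17 4-bromo-2-(tert-butyldimethylsilyloxy)-8-methyl-8-(4-methylpent-3-en-1-yl)-5,7-bis(3-methylbut-2-en-1-yl)bicyclo[3.3.1]non-3-en-9-one (C7 prenyl on the face of the C2–C4 bridge; C5 prenyl trans to the C7 prenyl; C8 methyl cis to the C7 prenyl; C2 epimers)
Conditions: [(t-Bu)2(2-biphenylyl)P]Au(NCMe)SbF6 (5 mol%), acetone containing H2O (2 equiv), rt
Reagents that add atoms: none
Why: The cationic monovalent gold complex binds the bromoalkyne and the enol silane carbon C5 adds to the terminal carbon C4 anti to gold; transfer of the silyl group to water unveils the C9 ketone and protodeauration leaves the C3=C4 vinyl bromide. The closest known reaction type is the gold-catalysed carbocyclisation of cyclic silyl enol ethers onto tethered alkynes and haloalkynes (a Conia-ene-type process) that gives bicyclo[3.3.1]nonenones. Ring A closes in the 6-endo-dig mode. The only new stereocentre, C5, is fixed by the tether: the arm sits on C1 cis to the C7 prenyl, so C4 can reach C5 only on that face and the C5 prenyl ends trans to the C7 prenyl. The step needs 6-endo over 5-exo closure, which the bulky biaryl phosphine and the bromine substituent (it polarises the alkyne and penalises attack at the internal carbon C3) should secure. It also needs cyclisation to outrun hydrolysis of the enol silane, which the robust tert-butyldimethylsilyl group favours, although ring B must pass through a boat-like arrangement to keep the C7 prenyl clear of the tether.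

Step 11
Reactants: 17 bicyclic silyl ether (name as in step 10)
Product: 18 4-bromo-2-hydroxy-8-methyl-8-(4-methylpent-3-en-1-yl)-5,7-bis(3-methylbut-2-en-1-yl)bicyclo[3.3.1]non-3-en-9-one (ring stereochemistry as in 17; C2 epimers)
Conditions: HF·pyridine, pyridine, THF, 0 °C to rt
Reagents that add atoms: none
Why: Fluoride-mediated desilylation of the secondary allylic silyl ether under buffered conditions should spare the vinyl bromide, the ketone and the prenyl groups, and retro-aldol opening is blocked because it would require a bridgehead enolate.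

Step 12
Reactants: 18 bicyclic allylic alcohol (name as in step 11)
Product: 19 4-bromo-8-methyl-8-(4-methylpent-3-en-1-yl)-5,7-bis(3-methylbut-2-en-1-yl)bicyclo[3.3.1]non-3-ene-2,9-dione (ring stereochemistry as in 17)
Conditions: DMP (Dess–Martin periodinane), CH2Cl2, rt
Reagents that add atoms: none
Why: Dess–Martin oxidation of the allylic alcohol gives the β-bromo enone and erases the uncontrolled C2 centre under neutral conditions that spare the alkenes.

Step 13
Reactants: 19 β-bromo enone (name as in step 12)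
Product: 20 4-methoxy-8-methyl-8-(4-methylpent-3-en-1-yl)-5,7-bis(3-methylbut-2-en-1-yl)bicyclo[3.3.1]non-3-ene-2,9-dione (ring stereochemistry as in 17)
Conditions: NaOMe, MeOH, 0 °C to rt
Reagents that add atoms: sodium methoxide, [Na+].[O-]C
Why: Addition–elimination (vinylogous acyl substitution) of methoxide at C4 exchanges bromide for methoxy and puts C4 at the ketone oxidation level, while the bridgehead C1–H cannot enolise and so keeps its configuration.

Step 14
Reactants: 20 vinylogous methyl ester (name as in step 13)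
Product: 21 4-methoxy-8-methyl-8-(4-methylpent-3-en-1-yl)-5,7-bis(3-methylbut-2-en-1-yl)-3-(trimethylsilyl)bicyclo[3.3.1]non-3-ene-2,9-dione (ring stereochemistry as in 17)
Conditions: LDA, TMSCl (in situ), THF, −78 °C
Reagents that add atoms: chlorotrimethylsilane, C[Si](C)(C)Cl
Why: Vinylic lithiation at C3 of the vinylogous ester with internal silyl quench (C-silylation) blocks the most acidic position so that the next base can only remove the bridgehead proton.

Step 15
Reactants: 22 (2R)-2-methylbutanoic acid
Product: 23 (2R)-2-methylbutanoyl chloride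
Conditions: (COCl)2, DMF (cat.), CH2Cl2, 0 °C to rt
Reagents that add atoms: oxalyl chloride, ClC(=O)C(Cl)=O
Why: Acid chloride formation through the chloroiminium species from oxalyl chloride and catalytic DMF runs without base and should not touch the α-stereocentre.

Step 16
Reactants: 21 C3-silylated vinylogous ester (name as in step 14); 23 (2R)-2-methylbutanoyl chloride
Product: 25 4-methoxy-8-methyl-1-[(2R)-2-methylbutanoyl]-8-(4-methylpent-3-en-1-yl)-5,7-bis(3-methylbut-2-en-1-yl)-3-(trimethylsilyl)bicyclo[3.3.1]non-3-ene-2,9-dione (ring stereochemistry as in 27), via bridgehead lithium species 24 (not isolated)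
Conditions: LiTMP, THF, −78 °C; then 23 (excess), −78 °C
Reagents that add atoms: none
Why: Bridgehead lithiation at C1 (a C–H acidified inductively by the C2 and C9 carbonyls) followed by C-acylation occurs with retention because a bridgehead carbanion cannot invert, and low temperature with excess acid chloride should limit ketene formation so that the (R) side-chain centre survives.

Step 17
Reactants: 25 acylated C3-silyl compound (name as in step 16)
Product: 26 4-methoxy-8-methyl-1-[(2R)-2-methylbutanoyl]-8-(4-methylpent-3-en-1-yl)-5,7-bis(3-methylbut-2-en-1-yl)bicyclo[3.3.1]non-3-ene-2,9-dione (ring stereochemistry as in 27)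
Conditions: TBAF, AcOH, THF, 0 °C
Reagents that add atoms: none
Why: Fluoride-induced protodesilylation of the α-silyl enone (vinylsilane cleavage) buffered with acetic acid removes the C3 blocking group without enolising the side-chain ketone.

Step 18
Reactants: 26 O-methyl ether of the target (name as in step 17)
Product: 27 (1S,5S,7S,8R)-4-hydroxy-8-methyl-1-[(2R)-2-methylbutanoyl]-8-(4-methylpent-3-en-1-yl)-5,7-bis(3-methylbut-2-en-1-yl)bicyclo[3.3.1]non-3-ene-2,9-dione (target)
Conditions: LiCl, DMSO, 120 °C; then dil. HCl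
Reagents that add atoms: none
Why: Nucleophilic demethylation of the vinylogous methyl ester by chloride (SN2 at the O-methyl group, Krapcho-type conditions) releases the enolised β-diketone of ring A under nearly neutral conditions that should leave the side-chain centre and the prenyl groups alone.

**Compound list**

1 | 5-methylhex-4-enal | CC(C)=CCCC=O | starting material
2 | but-3-en-2-one (methyl vinyl ketone) | CC(=O)C=C | starting material
3 | (2R)-2-(3-methylbut-2-en-1-yl)-5-oxohexanal | O=C[C@@H](CC=C(C)C)CCC(C)=O | intermediate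
4 | (4R)-4-(3-methylbut-2-en-1-yl)cyclohex-2-en-1-one | O=C1C=C[C@@H](CC=C(C)C)CC1 | intermediate
5 | trimethyl{[(3R,4R)-3-methyl-4-(3-methylbut-2-en-1-yl)cyclohex-1-en-1-yl]oxy}silane | C[Si](C)(C)OC1=C[C@H](C)[C@@H](CC=C(C)C)CC1 | intermediate
6 | (4R)-3-methyl-4-(3-methylbut-2-en-1-yl)cyclohex-2-en-1-one | O=C1C=C(C)[C@@H](CC=C(C)C)CC1 | intermediate
7 | lithium 5-methyl-4-(3-methylbut-2-en-1-yl)cyclohexa-1,5-dien-1-olate (prenyl-bearing centre as in 6) | [Li]OC1=CC[C@H](CC=C(C)C)C(C)=C1 | intermediate (not isolated)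
8 | 3-methyl-4,6-bis(3-methylbut-2-en-1-yl)cyclohex-2-en-1-one (ring C4 as in 6; both C6 epimers) | O=C1C=C(C)[C@@H](CC=C(C)C)CC1CC=C(C)C | intermediate
9 | 5-bromo-2-methylpent-2-ene | CC(C)=CCCBr | starting material
10 | 3-(trimethylsilyl)prop-2-ynal | C[Si](C)(C)C#CC=O | starting material
11 | (4-methylpent-3-en-1-yl)magnesium bromide | CC(C)=CCC[Mg]Br | intermediate (not isolated)
12 | bromomagnesium 3-methyl-3-(4-methylpent-3-en-1-yl)-4,6-bis(3-methylbut-2-en-1-yl)cyclohex-1-en-1-olate (homoprenyl trans to the ring-C4 prenyl) | Br[Mg]OC1=C[C@](C)(CCC=C(C)C)[C@@H](CC=C(C)C)CC1CC=C(C)C | intermediate (not isolated)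
13 | 2-[1-hydroxy-3-(trimethylsilyl)prop-2-yn-1-yl]-3-methyl-3-(4-methylpent-3-en-1-yl)-4,6-bis(3-methylbut-2-en-1-yl)cyclohexan-1-one (arm and methyl cis to the ring-C4 prenyl; carbinol and ring-C6 epimers) | C[Si](C)(C)C#CC(O)[C@@H]1C(=O)C(CC=C(C)C)C[C@H](CC=C(C)C)[C@@]1(C)CCC=C(C)C | intermediate
14 | 2-[1-(tert-butyldimethylsilyloxy)-3-(trimethylsilyl)prop-2-yn-1-yl]-3-methyl-3-(4-methylpent-3-en-1-yl)-4,6-bis(3-methylbut-2-en-1-yl)cyclohexan-1-one | C[Si](C)(C)C#CC(O[Si](C)(C)C(C)(C)C)[C@@H]1C(=O)C(CC=C(C)C)C[C@H](CC=C(C)C)[C@@]1(C)CCC=C(C)C | intermediate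
15 | 2-[3-bromo-1-(tert-butyldimethylsilyloxy)prop-2-yn-1-yl]-3-methyl-3-(4-methylpent-3-en-1-yl)-4,6-bis(3-methylbut-2-en-1-yl)cyclohexan-1-one | BrC#CC(O[Si](C)(C)C(C)(C)C)[C@@H]1C(=O)C(CC=C(C)C)C[C@H](CC=C(C)C)[C@@]1(C)CCC=C(C)C | intermediate
16 | 6-[3-bromo-1-(tert-butyldimethylsilyloxy)prop-2-yn-1-yl]-1-(tert-butyldimethylsilyloxy)-5-methyl-5-(4-methylpent-3-en-1-yl)-2,4-bis(3-methylbut-2-en-1-yl)cyclohex-1-ene | BrC#CC(O[Si](C)(C)C(C)(C)C)[C@@H]1C(O[Si](C)(C)C(C)(C)C)=C(CC=C(C)C)C[C@H](CC=C(C)C)[C@@]1(C)CCC=C(C)C | intermediate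
17 | 4-bromo-2-(tert-butyldimethylsilyloxy)-8-methyl-8-(4-methylpent-3-en-1-yl)-5,7-bis(3-methylbut-2-en-1-yl)bicyclo[3.3.1]non-3-en-9-one (C2 epimers) | [C@H]12C(O[Si](C)(C)C(C)(C)C)C=C(Br)[C@](CC=C(C)C)(C[C@H](CC=C(C)C)[C@@]1(C)CCC=C(C)C)C2=O | intermediate
18 | 4-bromo-2-hydroxy-8-methyl-8-(4-methylpent-3-en-1-yl)-5,7-bis(3-methylbut-2-en-1-yl)bicyclo[3.3.1]non-3-en-9-one (C2 epimers) | [C@H]12C(O)C=C(Br)[C@](CC=C(C)C)(C[C@H](CC=C(C)C)[C@@]1(C)CCC=C(C)C)C2=O | intermediate
19 | 4-bromo-8-methyl-8-(4-methylpent-3-en-1-yl)-5,7-bis(3-methylbut-2-en-1-yl)bicyclo[3.3.1]non-3-ene-2,9-dione | [C@H]12C(=O)C=C(Br)[C@](CC=C(C)C)(C[C@H](CC=C(C)C)[C@@]1(C)CCC=C(C)C)C2=O | intermediate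
20 | 4-methoxy-8-methyl-8-(4-methylpent-3-en-1-yl)-5,7-bis(3-methylbut-2-en-1-yl)bicyclo[3.3.1]non-3-ene-2,9-dione | [C@H]12C(=O)C=C(OC)[C@](CC=C(C)C)(C[C@H](CC=C(C)C)[C@@]1(C)CCC=C(C)C)C2=O | intermediate
21 | 4-methoxy-8-methyl-8-(4-methylpent-3-en-1-yl)-5,7-bis(3-methylbut-2-en-1-yl)-3-(trimethylsilyl)bicyclo[3.3.1]non-3-ene-2,9-dione | [C@H]12C(=O)C([Si](C)(C)C)=C(OC)[C@](CC=C(C)C)(C[C@H](CC=C(C)C)[C@@]1(C)CCC=C(C)C)C2=O | intermediate
22 | (2R)-2-methylbutanoic acid | CC[C@@H](C)C(=O)O | starting material
23 | (2R)-2-methylbutanoyl chloride | CC[C@@H](C)C(Cl)=O | intermediate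
24 | 1-lithio derivative of 21 (bridgehead lithium species) | [Li][C@]12C(=O)C([Si](C)(C)C)=C(OC)[C@](CC=C(C)C)(C[C@H](CC=C(C)C)[C@@]1(C)CCC=C(C)C)C2=O | intermediate (not isolated)
25 | 4-methoxy-8-methyl-1-[(2R)-2-methylbutanoyl]-8-(4-methylpent-3-en-1-yl)-5,7-bis(3-methylbut-2-en-1-yl)-3-(trimethylsilyl)bicyclo[3.3.1]non-3-ene-2,9-dione | CC[C@@H](C)C(=O)[C@]12C(=O)C([Si](C)(C)C)=C(OC)[C@](CC=C(C)C)(C[C@H](CC=C(C)C)[C@@]1(C)CCC=C(C)C)C2=O | intermediate
26 | 4-methoxy-8-methyl-1-[(2R)-2-methylbutanoyl]-8-(4-methylpent-3-en-1-yl)-5,7-bis(3-methylbut-2-en-1-yl)bicyclo[3.3.1]non-3-ene-2,9-dione | CC[C@@H](C)C(=O)[C@]12C(=O)C=C(OC)[C@](CC=C(C)C)(C[C@H](CC=C(C)C)[C@@]1(C)CCC=C(C)C)C2=O | intermediate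
27 | (1S,5S,7S,8R)-4-hydroxy-8-methyl-1-[(2R)-2-methylbutanoyl]-8-(4-methylpent-3-en-1-yl)-5,7-bis(3-methylbut-2-en-1-yl)bicyclo[3.3.1]non-3-ene-2,9-dione | CC[C@@H](C)C(=O)[C@]12C(=O)C=C(O)[C@](CC=C(C)C)(C[C@H](CC=C(C)C)[C@@]1(C)CCC=C(C)C)C2=O | target

**Step count and risks**

Total step count: 18. Longest linear sequence: 17 steps (steps 1–14 and 16–18); step 15 is a one-step side branch.

Steps most likely to fail:

1. Step 6. The facial selectivity of the enolate trapping is the least secure stereochemical assignment of the route. The aldehyde may instead add to C1 from the homoprenyl face, anti to the C7 prenyl, because that approach lets the enolate react in the conformer that has both prenyl-type groups equatorial. The resulting C1 epimer would close ring A on the wrong face. The fallback sets C1 by kinetic protonation instead of by C–C bond formation and sets out from 13 of either C1 configuration. Mesylation and elimination (MsCl, Et3N; then DBU, which also equilibrates C5 towards the series with the C5 prenyl cis to the C7 prenyl) give the alkylidene ketone F1. Nucleophilic epoxidation of its electron-poor double bond (t-BuOOH, DBU) gives the spiro-epoxy ketone F2. Reductive opening with SmI2 in THF/MeOH at −90 °C cleaves the C1–O bond to a trivalent samarium enolate. Its axial protonation, anti to the axial C8 methyl in the chair that holds all three side chains equatorial, should deliver hydrogen trans to the C7 prenyl. The fallback comes back to the route at 13, now with the arm cis to the C7 prenyl.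

2. Step 10. Closure may be slow because ring B has to adopt a boat-like arrangement with the C7 prenyl on the side of the tether, so protodesilylation of the enol silane or 5-exo closure could compete. The fallback closes the same C4–C5 bond by conjugate addition at the C2 ketone oxidation level and sets out from 13. Acetylation (Ac2O, DMAP, pyridine) gives the acetate F3; NBS with catalytic AgNO3 gives the bromoalkyne acetate F4; TBSOTf and Et3N give the enol silane acetate F5. Methanolysis (K2CO3, MeOH, 0 °C) gives the propargylic alcohol F6, and DMP gives the bromo-ynone F7. An intramolecular Mukaiyama–Michael addition (ZnBr2, CH2Cl2, −78 °C, aqueous work-up) then joins C5 to the ynone β-carbon C4, again 6-endo and again on the face fixed by the C1 tether. The fallback comes back to the route at 19 and makes steps 11 and 12 unnecessary.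

3. Step 16. The amide base or the bridgehead anion may deprotonate the acid chloride to a ketene, which would lower conversion and scramble the (R) side-chain centre. The fallback uses aldehyde addition and oxidation and sets out from 21 and 22. Reduction of 22 with LiAlH4 gives (2R)-2-methylbutan-1-ol F8, and oxidation with TEMPO, NaOCl and KBr gives (2R)-2-methylbutanal F9. The bridgehead anion 24, made from 21 with LiTMP at −78 °C, adds to F9 to give the bridgehead carbinol F10. DMP oxidation then gives the ketone, and the fallback comes back to the route at 25.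

Further compounds
F1 | step 6 | 3-methyl-3-(4-methylpent-3-en-1-yl)-4,6-bis(3-methylbut-2-en-1-yl)-2-[3-(trimethylsilyl)prop-2-yn-1-ylidene]cyclohexan-1-one | C[Si](C)(C)C#CC=C1C(=O)C(CC=C(C)C)C[C@H](CC=C(C)C)[C@@]1(C)CCC=C(C)C
F2 | step 6 | 8-methyl-8-(4-methylpent-3-en-1-yl)-5,7-bis(3-methylbut-2-en-1-yl)-2-[(trimethylsilyl)ethynyl]-1-oxaspiro[2.5]octan-4-one | C[Si](C)(C)C#CC1OC12C(=O)C(CC=C(C)C)C[C@H](CC=C(C)C)[C@@]2(C)CCC=C(C)C
F3 | step 10 | 1-[2-methyl-2-(4-methylpent-3-en-1-yl)-3,5-bis(3-methylbut-2-en-1-yl)-6-oxocyclohexyl]-3-(trimethylsilyl)prop-2-yn-1-yl acetate | C[Si](C)(C)C#CC(OC(C)=O)[C@@H]1C(=O)C(CC=C(C)C)C[C@H](CC=C(C)C)[C@@]1(C)CCC=C(C)C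
F4 | step 10 | 3-bromo-1-[2-methyl-2-(4-methylpent-3-en-1-yl)-3,5-bis(3-methylbut-2-en-1-yl)-6-oxocyclohexyl]prop-2-yn-1-yl acetate | BrC#CC(OC(C)=O)[C@@H]1C(=O)C(CC=C(C)C)C[C@H](CC=C(C)C)[C@@]1(C)CCC=C(C)C
F5 | step 10 | 3-bromo-1-[2-(tert-butyldimethylsilyloxy)-6-methyl-6-(4-methylpent-3-en-1-yl)-3,5-bis(3-methylbut-2-en-1-yl)cyclohex-2-en-1-yl]prop-2-yn-1-yl acetate | BrC#CC(OC(C)=O)[C@@H]1C(O[Si](C)(C)C(C)(C)C)=C(CC=C(C)C)C[C@H](CC=C(C)C)[C@@]1(C)CCC=C(C)C
F6 | step 10 | 3-bromo-1-[2-(tert-butyldimethylsilyloxy)-6-methyl-6-(4-methylpent-3-en-1-yl)-3,5-bis(3-methylbut-2-en-1-yl)cyclohex-2-en-1-yl]prop-2-yn-1-ol | BrC#CC(O)[C@@H]1C(O[Si](C)(C)C(C)(C)C)=C(CC=C(C)C)C[C@H](CC=C(C)C)[C@@]1(C)CCC=C(C)C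
F7 | step 10 | 3-bromo-1-[2-(tert-butyldimethylsilyloxy)-6-methyl-6-(4-methylpent-3-en-1-yl)-3,5-bis(3-methylbut-2-en-1-yl)cyclohex-2-en-1-yl]prop-2-yn-1-one | BrC#CC(=O)[C@@H]1C(O[Si](C)(C)C(C)(C)C)=C(CC=C(C)C)C[C@H](CC=C(C)C)[C@@]1(C)CCC=C(C)C
F8 | step 16 | (2R)-2-methylbutan-1-ol | CC[C@@H](C)CO
F9 | step 16 | (2R)-2-methylbutanal | CC[C@@H](C)C=O
F10 | step 16 | 1-[(2R)-1-hydroxy-2-methylbutyl]-4-methoxy-8-methyl-8-(4-methylpent-3-en-1-yl)-5,7-bis(3-methylbut-2-en-1-yl)-3-(trimethylsilyl)bicyclo[3.3.1]non-3-ene-2,9-dione (carbinol epimers) | CC[C@@H](C)C(O)[C@]12C(=O)C([Si](C)(C)C)=C(OC)[C@](CC=C(C)C)(C[C@H](CC=C(C)C)[C@@]1(C)CCC=C(C)C)C2=O
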